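**Strategy.** Ring A of robustol (the ring with one OH) is a resorcinol: its ether carbon C–O and its C–OH carbon are meta. One oxidation level down this pair is a 3-chlorocyclohex-2-enone, a vinylogous acid chloride. The route therefore builds ring A from an open chain (enone plus malonate) as a 5-alkylcyclohexane-1,3-dione, and closes the 22-membered ring by addition–elimination of the ring B phenoxide (4-OH of a 3,5-dimethoxyphenol) at C3 of the chloroenone, forming the diaryl ether C–O bond without metal or auxiliary activating group. The precursor is a racemic chloroenone tethered by (CH2)14 to the free syringol-type phenol; dehydrogenation then turns the activating carbonyl into the ring A hydroxyl.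

Key step: step 5

Remark: 1,15-hexadecadiene is taken as a purchasable α,ω-diene; ring B is carried as its 3,5-dimethyl ether, so the free 4-OH of commercial 4-bromo-2,6-dimethoxyphenol is the oxygen that becomes the ether oxygen.

**Step 1**
Reactants: 1 1,15-hexadecadiene; 2 4-bromo-2,6-dimethoxyphenol
Product: 4 4-(hexadec-15-en-1-yl)-2,6-dimethoxyphenol, via B-(hexadec-15-enyl)-9-BBN 3 (not isolated)
Conditions: 1 (excess), 9-BBN, THF, 0 °C to rt; then 2, Pd(OAc)2, SPhos, aq. K3PO4, THF, 65 °C
Reagents that add atoms: none
Why: Anti-Markovnikov hydroboration of one terminal alkene (excess diene keeps the reaction at one end and is recovered) followed by B-alkyl Suzuki–Miyaura sp3–sp2 coupling, in which the bromophenol reacts as its phenoxide and the electron-rich biarylphosphine supports oxidative addition to the electron-rich aryl bromide.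

**Step 2**
Reactants: 4 4-(hexadec-15-en-1-yl)-2,6-dimethoxyphenol; 5 methyl vinyl ketone
Product: 6 (E)-18-(4-hydroxy-3,5-dimethoxyphenyl)octadec-3-en-2-one
Conditions: 5 (excess), second-generation Hoveyda–Grubbs catalyst RuCl2(H2IMes)(=CH-C6H4-2-OiPr) (cat.), CH2Cl2, 40 °C
Reagents that add atoms: none
Why: Olefin cross-metathesis of an unhindered terminal alkene with an electron-poor enone that homodimerises only slowly should favour the cross product as the E alkene, and the ruthenium carbene tolerates the free phenol.

**Step 3**
Reactants: 6 (E)-18-(4-hydroxy-3,5-dimethoxyphenyl)octadec-3-en-2-one; 7 diethyl malonate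
Product: 11 5-[14-(4-hydroxy-3,5-dimethoxyphenyl)tetradecyl]cyclohexane-1,3-dione, via Michael adduct 8 (not isolated), via cyclic keto ester 9 (not isolated), via keto acid 10 (not isolated)
Conditions: NaOEt (excess), EtOH, reflux, under argon; then aq. NaOH, reflux; then aq. HCl, reflux
Reagents that add atoms: none
Why: Michael addition of sodiomalonate, intramolecular Claisen (Dieckmann-type) condensation of the methyl ketone onto one ester, saponification and decarboxylation of the β-keto acid is the classical dimedone-type construction of a 5-substituted cyclohexane-1,3-dione; the carbon created in the Michael step is racemic in 8–10 and ceases to be a stereocenter in the symmetric diketone.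

**Step 4**
Reactants: 11 5-[14-(4-hydroxy-3,5-dimethoxyphenyl)tetradecyl]cyclohexane-1,3-dione
Product: 12 3-chloro-5-[14-(4-hydroxy-3,5-dimethoxyphenyl)tetradecyl]cyclohex-2-en-1-one (racemic)
Conditions: (COCl)2 (slight excess), DMF (cat.), CH2Cl2, 0 °C, no amine base
Reagents that add atoms: oxalyl chloride ClC(=O)C(Cl)=O
Why: The dione reacts as a vinylogous carboxylic acid with the chloroiminium species to give the vinylogous acid chloride, while the hindered phenol should not be acylated without base and, being un-ionised, cannot add to the chloroenone; the two carbonyls are equivalent, so one racemic chloroenone results.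

**Step 5**
Reactants: 12 3-chloro-5-[14-(4-hydroxy-3,5-dimethoxyphenyl)tetradecyl]cyclohex-2-en-1-one
Product: 13 macrocyclic vinylogous aryl ester (3-aryloxycyclohex-2-en-1-one whose aryloxy oxygen is O-4 of the 3,5-dimethoxyphenyl ring and whose C5 is tied by (CH2)14 to the carbon para to that oxygen; 22-membered ring, racemic)
Conditions: Cs2CO3, MeCN, 70 °C, syringe-pump addition of 12 to about 1 mM, under argon
Reagents that add atoms: none
Why: Cs2CO3 converts the phenol of 12 into its phenoxide, which adds in conjugate fashion to C3 of the 3-chlorocyclohex-2-enone and expels chloride from the resulting enolate (addition–elimination, nucleophilic vinylic substitution at a vinylogous acid chloride), so the ring B oxygen becomes bonded to the future ether carbon of ring A. The closest known reaction is the intermolecular etherification of phenols with 3-chlorocyclohex-2-enones under carbonate bases, run here intramolecularly under high dilution in the manner of a macrolactonisation. One ring is closed, the 22-membered macrocycle, by a 22-exo-trig attack (C2=C3 of the enone lies outside the new ring), and the flexible (CH2)14 tether adds no strain. No stereocenter is formed; the existing C5 center is racemic, is untouched here and is erased in step 6. The step needs O- over C-attack and ring closure over oligomerisation: both ortho positions of the phenoxide carry OMe and the para position carries the chain, so only oxygen can react, chloride sits on the only electrophilic β-carbon, and slow addition keeps the bimolecular pathway down. Because the activating carbonyl is the future ring A hydroxyl, nothing has to be removed afterwards except two hydrogens.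

**Step 6**
Reactants: 13 macrocyclic vinylogous aryl ester
Product: 17 robustol ring B dimethyl ether, via selenide 14 (not isolated), via selenoxide 15 (not isolated), via dienone 16 (not isolated)
Conditions: LiN(iPr)2, THF, −78 °C; PhSeBr; then aq. H2O2, pyridine, CH2Cl2, 0 °C to rt
Reagents that add atoms: none
Why: Kinetic α'-deprotonation (C6) of the vinylogous ester, selenenylation and oxidation give a selenoxide whose syn-elimination toward H-5 forms the cross-conjugated dienone, which tautomerises irreversibly to the phenol (selenoxide dehydrogenation); this removes the C5 stereocenter.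

**Step 7**
Reactants: 17 robustol ring B dimethyl ether
Product: 18 robustol
Conditions: BBr3 (excess), CH2Cl2, −78 °C to rt; then H2O, under argon
Reagents that add atoms: none
Why: Lewis acid-mediated cleavage of the two aryl methyl ethers (boron coordinates the ether oxygen, bromide removes the methyl group by SN2), to which the diaryl ether and the alkyl chain are inert.

**Compound list**
1 | 1,15-hexadecadiene | C=CCCCCCCCCCCCCCC=C | starting material
2 | 4-bromo-2,6-dimethoxyphenol | COc1cc(Br)cc(OC)c1O | starting material
3 | 9-(hexadec-15-en-1-yl)-9-borabicyclo[3.3.1]nonane (not isolated) | C=CCCCCCCCCCCCCCCB1C2CCCC1CCC2 | intermediate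
4 | 4-(hexadec-15-en-1-yl)-2,6-dimethoxyphenol | C=CCCCCCCCCCCCCCCc1cc(OC)c(O)c(OC)c1 | intermediate
5 | methyl vinyl ketone (but-3-en-2-one) | CC(=O)C=C | starting material
6 | (E)-18-(4-hydroxy-3,5-dimethoxyphenyl)octadec-3-en-2-one | CC(=O)/C=C/CCCCCCCCCCCCCCc1cc(OC)c(O)c(OC)c1 | intermediate
7 | diethyl malonate | CCOC(=O)CC(=O)OCC | starting material
8 | diethyl 2-[1-(4-hydroxy-3,5-dimethoxyphenyl)-17-oxooctadecan-15-yl]propanedioate (racemic, not isolated) | CCOC(=O)C(C(=O)OCC)C(CC(C)=O)CCCCCCCCCCCCCCc1cc(OC)c(O)c(OC)c1 | intermediate
9 | ethyl 6-[14-(4-hydroxy-3,5-dimethoxyphenyl)tetradecyl]-2,4-dioxocyclohexane-1-carboxylate (racemic, present as its sodium enolate, not isolated) | CCOC(=O)C1C(CCCCCCCCCCCCCCc2cc(OC)c(O)c(OC)c2)CC(=O)CC1=O | intermediate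
10 | 6-[14-(4-hydroxy-3,5-dimethoxyphenyl)tetradecyl]-2,4-dioxocyclohexane-1-carboxylic acid (racemic, not isolated) | OC(=O)C1C(CCCCCCCCCCCCCCc2cc(OC)c(O)c(OC)c2)CC(=O)CC1=O | intermediate
11 | 5-[14-(4-hydroxy-3,5-dimethoxyphenyl)tetradecyl]cyclohexane-1,3-dione | O=C1CC(CCCCCCCCCCCCCCc2cc(OC)c(O)c(OC)c2)CC(=O)C1 | intermediate
12 | 3-chloro-5-[14-(4-hydroxy-3,5-dimethoxyphenyl)tetradecyl]cyclohex-2-en-1-one (racemic) | ClC1=CC(=O)CC(CCCCCCCCCCCCCCc2cc(OC)c(O)c(OC)c2)C1 | intermediate
13 | macrocyclic vinylogous aryl ester: 22-membered ring closed between O-4 of the 3,5-dimethoxyphenyl ring and C3 of the cyclohex-2-en-1-one, with C5 carrying the (CH2)14 tether (racemic) | O=C1C=C2CC(C1)CCCCCCCCCCCCCCc1cc(OC)c(O2)c(OC)c1 | intermediate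
14 | 6-(phenylselanyl) derivative of 13 (racemic, mainly trans to the chain, not isolated) | O=C1C=C2CC(C1[Se]c3ccccc3)CCCCCCCCCCCCCCc1cc(OC)c(O2)c(OC)c1 | intermediate
15 | selenoxide of 14 (mixture of isomers, not isolated) | O=C1C=C2CC(C1[Se](=O)c3ccccc3)CCCCCCCCCCCCCCc1cc(OC)c(O2)c(OC)c1 | intermediate
16 | macrocyclic 3-aryloxy-5-alkylcyclohexa-2,5-dien-1-one, keto tautomer of 17 (not isolated) | O=C1C=C2CC(=C1)CCCCCCCCCCCCCCc1cc(OC)c(O2)c(OC)c1 | intermediate
17 | robustol ring B dimethyl ether (robustol with both ring B hydroxyls as OMe) | Oc1cc2cc(c1)Oc1c(OC)cc(cc1OC)CCCCCCCCCCCCCC2 | intermediate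
18 | robustol | Oc1cc2cc(c1)Oc1c(O)cc(cc1O)CCCCCCCCCCCCCC2 | target

**Total step count:** 7. **Longest linear sequence:** 7 steps (1 to 18). The target has no stereocenter; the only stereocenter on the way (C5 of ring A at the cyclohexenone level) is racemic and is removed in step 6.

**Steps most likely to fail**

1. Step 5. Intermolecular addition–elimination may outpace ring closure and give linear and cyclic oligomers, or the carbonate may deprotonate C4 of the chloroenone so that the halide is lost to hydrolysis. The fallback forms the same C–O bond on an aromatic ring A by copper catalysis. It sets out from 11 and comes back at 17.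
   - Treatment of 11 with (COBr)2 and catalytic DMF in CH2Cl2 should give 3-bromo-5-[14-(4-hydroxy-3,5-dimethoxyphenyl)tetradecyl]cyclohex-2-en-1-one F1.
   - Two equivalents of LiN(iPr)2 (the first for the phenol) and PhSeBr at −78 °C should give 3-bromo-5-[14-(4-hydroxy-3,5-dimethoxyphenyl)tetradecyl]-6-(phenylselanyl)cyclohex-2-en-1-one F2.
   - Oxidation at selenium with mCPBA at −78 °C and warming with Et3N should bring about syn-elimination and tautomerisation to 3-bromo-5-[14-(4-hydroxy-3,5-dimethoxyphenyl)tetradecyl]phenol F3.
   - An Ullmann macrocyclisation (CuI, N,N-dimethylglycine, Cs2CO3, 1,4-dioxane, 100 °C, high dilution) should then join the ring B oxygen to the brominated carbon and give 17. The ring A phenoxide cannot reach its own C–Br bond within one molecule.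

2. Step 4. The reagent may acylate or formylate the phenol oxygen, or the phenol may add to the chloroenone while the crude product is concentrated. The fallback masks the phenol and releases it only at the moment of ring closure. It sets out from 11 and comes back at 13.
   - TBSCl and imidazole in DMF should silylate both the phenol and the enol, giving 3-(tert-butyldimethylsilyloxy)-5-{14-[4-(tert-butyldimethylsilyloxy)-3,5-dimethoxyphenyl]tetradecyl}cyclohex-2-en-1-one F4.
   - A mildly acidic aqueous work-up should hydrolyse only the labile enol silyl ether, giving 5-{14-[4-(tert-butyldimethylsilyloxy)-3,5-dimethoxyphenyl]tetradecyl}cyclohexane-1,3-dione F5.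
   - (COCl)2 with catalytic DMF should then give 3-chloro-5-{14-[4-(tert-butyldimethylsilyloxy)-3,5-dimethoxyphenyl]tetradecyl}cyclohex-2-en-1-one F6.
   - CsF in DMF at 60 °C under high dilution should cleave the aryl silyl ether, and the phenoxide set free should close the ring as in step 5 to give 13.

3. Step 6. Deprotonation at C4 instead of C6 may lead to selenenylation at C2 or C4, or the amide base may attack C3, expel the aryloxide and open the macrocycle. The fallback replaces the stoichiometric enolate chemistry by catalytic C–H dehydrogenation. It sets out from 13 and comes back at 17.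
   - Pd(OCOCF3)2, 2-(dimethylamino)pyridine and TsOH under O2 in DMSO at 80 °C should form a divalent palladium enolate at C6.
   - β-Hydride elimination from C5 should give dienone 16, which tautomerises to 17, while O2 reoxidises zerovalent palladium. No new compound is made.

**Further compounds**
F1 | step 5 | 3-bromo-5-[14-(4-hydroxy-3,5-dimethoxyphenyl)tetradecyl]cyclohex-2-en-1-one (racemic) | BrC1=CC(=O)CC(CCCCCCCCCCCCCCc2cc(OC)c(O)c(OC)c2)C1
F2 | step 5 | 3-bromo-5-[14-(4-hydroxy-3,5-dimethoxyphenyl)tetradecyl]-6-(phenylselanyl)cyclohex-2-en-1-one (racemic) | BrC1=CC(=O)C([Se]c3ccccc3)C(CCCCCCCCCCCCCCc2cc(OC)c(O)c(OC)c2)C1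
F3 | step 5 | 3-bromo-5-[14-(4-hydroxy-3,5-dimethoxyphenyl)tetradecyl]phenol | Oc1cc(Br)cc(CCCCCCCCCCCCCCc2cc(OC)c(O)c(OC)c2)c1
F4 | step 4 | 3-(tert-butyldimethylsilyloxy)-5-{14-[4-(tert-butyldimethylsilyloxy)-3,5-dimethoxyphenyl]tetradecyl}cyclohex-2-en-1-one (racemic) | CC(C)(C)[Si](C)(C)OC1=CC(=O)CC(CCCCCCCCCCCCCCc2cc(OC)c(O[Si](C)(C)C(C)(C)C)c(OC)c2)C1
F5 | step 4 | 5-{14-[4-(tert-butyldimethylsilyloxy)-3,5-dimethoxyphenyl]tetradecyl}cyclohexane-1,3-dione | O=C1CC(CCCCCCCCCCCCCCc2cc(OC)c(O[Si](C)(C)C(C)(C)C)c(OC)c2)CC(=O)C1
F6 | step 4 | 3-chloro-5-{14-[4-(tert-butyldimethylsilyloxy)-3,5-dimethoxyphenyl]tetradecyl}cyclohex-2-en-1-one (racemic) | ClC1=CC(=O)CC(CCCCCCCCCCCCCCc2cc(OC)c(O[Si](C)(C)C(C)(C)C)c(OC)c2)C1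
F0 | step 6 | none | none
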